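The readings stem from a simulated flask for substances that don't exist; scatter was added.

What beta, epsilon and eta had left standing at their highest readings I counted in mM, as c(mono adduct), and not in percent of the charge.

| flask | starting material | solid reagent | remark | time |
|---|---|---|---|---|
| beta | 48 mM | 1.2 equiv | run made earlier |  |
| epsilon | 75 mM | 1.2 equiv | run made earlier |  |
| eta | 34 mM | 1.8 equiv | run made earlier |  |
| flask | 34 mM | 1.20 equiv |  | 2.0 h |

- beta (time / min: mono adduct / %): 4.00: 10.7; 6.00: 16.2; 10.0: 22.5; 15.0: 24.0; 25.0: 20.5; 40.0: 13.7; 80.0: 5.2
- epsilon (time / min: mono adduct / %): 4.00: 8.0; 6.00: 11.6; 10.0: 14.8; 15.0: 17.5; 25.0: 14.8; 40.0: 9.1; 80.0: 3.2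
- eta (time / min: mono adduct / %): 4.00: 14.0; 8.00: 25.0; 15.0: 30.2; 30.0: 22.8; 80.0: 6.2

(standard deviation of a reading: 0.5 percentage points)

- at the start none of the solid reagent is in solution

- time up to 2.0 h at which mono adduct stands highest
- the amount of mono adduct, in percent of the starting material charged, at that time

First I asked whether the highest reading follows the charge. At 1.2 equiv, the highest reading of beta was 11.5 mM and that of epsilon 13.1 mM. The charge grew 1.56-fold but the peak only 1.14-fold. So I read the peak slope, the log-log slope of peak c(mono adduct) against starting concentration at fixed equivalents, as 0.292.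

Next I asked whether the reagent loading matters. Carried from beta down to 34 mM, the slope gives 10.4 mM. The highest reading of eta, at that concentration with 1.8 equiv, was 10.3 mM, which is close, so I made no correction for the flask's 1.20 equiv.

My reckoning for the flask was therefore 30.6%, with its peak placed near the 15.0 min reading, where beta, epsilon and eta each stood highest. The forecast said 30% at 0.23 h, a little lower than mine: “I expect a curve close to eta's”.

The flask gives 30.4% at 0.231 h, which is 10.3 mM.

    starting material + partner → mono adduct + by-product (k = 0.310 L mol⁻¹ s⁻¹)
    partner + mono adduct → bis adduct + by-product (k = 0.0160 L mol⁻¹ s⁻¹)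
    partner + bis adduct → triple product + by-product (k = 0.670 L mol⁻¹ s⁻¹)
    solid reagent ⇌ partner, rate k4*(cs4 - [partner]) while solid is left; crystals form when [partner] > cs4 (solubility = 30.0 mM, k = 0.00200 s⁻¹)
    crystals ⇌ by-product, rate k5*(cs5 - [by-product]) while solid is left; crystals form when [by-product] > cs5 (solubility = 0.900 mM, k = 0.0590 s⁻¹)
    2 starting material → self-condensation product (k = 0.110 L mol⁻¹ s⁻¹)

The flask's peak stands close to the 10.4 mM from the peak slope. On the neighbouring flask with 20 mM of starting material, the same slope gives 8.92 mM, or 44.6%. That neighbour's simulated peak is 41.7%, which is 8.34 mM, so the reckoning stands higher. The neighbour's percentage exceeds the flask's, while its c(mono adduct) is lower. At 2.00 h the neighbour still holds 22.0% mono adduct.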